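**Plan**

Locants: flavan numbering is used (ring C = O1, C2–C4; ring A = C4a–C8a; ring B = C1'–C6'). Ring D is O4'–C2''(Me2)–C3''–C4''–C5'–C4'.
- **Cuts (retro):** the cis C3''–OH/C4''–OH pair goes back, via a temporary cyclic carbonate and the epoxide, to the C3''=C4'' chromene. One pericyclic event then cuts C4''–C5' (ring D) and C2'–CH2 (prenyl) together, back to the catechol bis-ether O4'–CMe2–C≡CH / O3'–CMe2–CH=CH2. Finally O1–C2 and C3–C4 of ring C are cut.
- **Enabling feature:** on ring B, O3' has only C2' and O4' has only C5' as a C–H ortho carbon. The target carries its two C5 units exactly there, so both are Claisen retrons, the regiochemistry is forced, and the pentasubstituted ring B is completed in one operation.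
- **Forward order:** rings A and B are bought and joined by an aldol condensation (C3–C4). Ring C closes in step 7 and ring D closes last, in step 9.
- **Stereochemistry:** C2 (S) comes from catalyst-controlled transfer hydrogenation to the (R)-carbinol followed by SN2 inversion. C3''/C4'' (R,R) come from (R,R)-Mn(salen) epoxidation, and the cis relation is kept by double inversion at C4'' inside the carbonate ring.

Key step: step 9

Remark: the acetal carbon of the THP group is not controlled, so 9–13 are epimer mixtures at that carbon only; it is removed in step 8.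

**Step 1**
Reactants: 1 3,4-dihydroxyacetophenone; 2 3-chloro-3-methylbut-1-yne
Product: 3 1-[3-hydroxy-4-(2-methylbut-3-yn-2-yloxy)phenyl]ethanone
Conditions: K2CO3 (1.0 equiv), KI (cat.), CuI (cat.), acetone, 50 °C, Ar
Reagents that add atoms: none
Why: Copper-assisted O-alkylation of a phenoxide with a tertiary propargylic chloride; with one equivalent of weak base only the 4-OH, acidified by the para acetyl group, is ionised, so the ether should form at O4 and leave the 3-OH free.

**Step 2**
Reactants: 4 2-methylbut-3-en-2-ol
Product: 6 methyl 2-methylbut-3-en-2-yl carbonate, via lithium alkoxide 5 (not isolated)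
Conditions: n-BuLi, THF, −78 → 0 °C; then ClCO2Me, 0 °C → rt
Reagents that add atoms: methyl chloroformate, COC(=O)Cl; n-butyllithium, [Li]CCCC (lithium of 5 only)
Why: Acylation of a preformed tertiary alkoxide with a chloroformate is the standard way to the mixed carbonate that serves as π-allyl precursor.

**Step 3**
Reactants: 3 1-[3-hydroxy-4-(2-methylbut-3-yn-2-yloxy)phenyl]ethanone; 6 methyl 2-methylbut-3-en-2-yl carbonate
Product: 7 1-[3-(2-methylbut-3-en-2-yloxy)-4-(2-methylbut-3-yn-2-yloxy)phenyl]ethanone
Conditions: Pd(PPh3)4 (3 mol %), THF, 0–5 °C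
Reagents that add atoms: none
Why: Tsuji–Trost O-allylation in which Pd(0) ionises 6 with loss of CO2, the methoxide set free deprotonates the 3-OH, and under kinetic control at low temperature the phenoxide attacks the more substituted terminus of the 1,1-dimethylallyl complex to give the tertiary (reverse prenyl) ether, as known for crowded catechol ethers, while the aryl propargyl ether is not ionised.

**Step 4**
Reactants: 8 2,4-dihydroxybenzaldehyde
Product: 9 2-hydroxy-4-(oxan-2-yloxy)benzaldehyde
Conditions: 3,4-dihydro-2H-pyran, PPTS (cat.), CH2Cl2, rt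
Reagents that add atoms: 3,4-dihydro-2H-pyran, C1=COCCC1
Why: Acid-catalysed acetalisation that should stop at the 4-OH because the 2-OH is held in a hydrogen bond to the formyl group.

**Step 5**
Reactants: 7 1-[3-(2-methylbut-3-en-2-yloxy)-4-(2-methylbut-3-yn-2-yloxy)phenyl]ethanone; 9 2-hydroxy-4-(oxan-2-yloxy)benzaldehyde
Product: 10 (E)-3-[2-hydroxy-4-(oxan-2-yloxy)phenyl]-1-[3-(2-methylbut-3-en-2-yloxy)-4-(2-methylbut-3-yn-2-yloxy)phenyl]prop-2-en-1-one
Conditions: KOH (3 equiv), EtOH, rt; aq NH4Cl work-up (pH 7)
Reagents that add atoms: none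
Why: Claisen–Schmidt condensation with E1cB dehydration to the (E)-enone, known for salicylaldehydes used as their phenoxides, and all ethers, the alkyne and the THP acetal are stable to base.

**Step 6**
Reactants: 10 the (E)-enone
Product: 12 (1R)-3-[2-hydroxy-4-(oxan-2-yloxy)phenyl]-1-[3-(2-methylbut-3-en-2-yloxy)-4-(2-methylbut-3-yn-2-yloxy)phenyl]propan-1-ol, via dihydrochalcone 11 (not isolated)
Conditions: RuCl[(R,R)-TsDPEN](p-cymene) (2 mol %), HCO2Na (10 equiv), MeOH/H2O 2:1, 40 °C
Reagents that add atoms: none
Why: Noyori-type asymmetric transfer hydrogenation, known to take chalcones through 1,4- and then 1,2-hydride transfer in one pot; the polar outer-sphere hydride leaves the unpolarised vinyl and ethynyl groups alone, and the (R,R)-catalyst reduces aryl ketone 11 on the face fixed by the CH/π contact with ring B to give the (R)-carbinol.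

**Step 7**
Reactants: 12 the (1R)-carbinol
Product: 13 (2S)-2-[3-(2-methylbut-3-en-2-yloxy)-4-(2-methylbut-3-yn-2-yloxy)phenyl]-7-(oxan-2-yloxy)chromane
Conditions: PPh3, DIAD, toluene/THF, 0 °C
Reagents that add atoms: none
Why: Intramolecular Mitsunobu etherification (6-exo-tet) in which the only free phenol displaces the oxyphosphonium group by SN2, so that (R) is inverted to (2S), the low temperature and low polarity being chosen to suppress ionisation of the p-alkoxybenzylic centre.

**Step 8**
Reactants: 13 the 7-O-THP flavan
Product: 14 (2S)-2-[3-(2-methylbut-3-en-2-yloxy)-4-(2-methylbut-3-yn-2-yloxy)phenyl]chroman-7-ol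
Conditions: PPTS (0.1 equiv), MeOH, rt
Reagents that add atoms: none
Why: Acetal exchange in which the aryl THP acetal ionises to an oxocarbenium ion far faster than the tertiary allyl and propargyl aryl ethers or the C2–O1 bond can ionise under pyridinium acid, and the removal is placed here so that no acid is needed once the diol is in place.

**Step 9**
Reactants: 14 (2S)-2-[3-(2-methylbut-3-en-2-yloxy)-4-(2-methylbut-3-yn-2-yloxy)phenyl]chroman-7-ol
Product: 18 (2S)-2-[8-hydroxy-2,2-dimethyl-7-(3-methylbut-2-enyl)-2H-chromen-6-yl]chroman-7-ol, via o-prenylphenol propargyl ether 15 (not isolated), via allenylcatechol 16 (not isolated), via o-quinone methide 17 (not isolated)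
Conditions: PhNEt2 (degassed, 0.05 M), Ar, 120 °C, 1 h, then 190 °C, 2 h
Reagents that add atoms: none
Why: Two aromatic Claisen rearrangements run one after the other in the same flask: the tertiary allyl ether on O3' shifts first ([3,3], CH2 terminus to C2', then enolisation) to give 15, and at the higher temperature the tertiary propargyl ether on O4' shifts to C5' to give allenylcatechol 16, whose O4'–H migrates to the central allene carbon ([1,5]-H) to form the (Z)-o-quinone methide 17. Ring D then closes by a thermal disrotatory oxa-6π electrocyclisation of 17 (O4'–C2'' bond, formally 6-endo), driven by rearomatisation of ring B. The closest known reaction types are the rearrangement of aryl 1,1-dimethylallyl ethers to o-prenylphenols and that of aryl 1,1-dimethylpropargyl ethers to 2,2-dimethyl-2H-chromenes, both accelerated by the gem-dimethyl groups. No stereocentre is formed, and C2 should be a spectator because O4' is free only in short-lived 16 and the medium is neither acidic nor strongly basic, so a p-quinone-methide opening of ring C should not compete. The selectivity needed is positional and the substrate secures it: each ether oxygen has a single C–H ortho carbon (C2' for O3', C5' for O4'), and a shift to the oxygen-bearing ortho carbon gives a dienone that cannot enolise and reverts. The amine solvent scavenges traces of acid, so the new o-prenylphenol should not cyclise to a chroman and the tertiary allyl ether should not ionise.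

**Step 10**
Reactants: 18 the chromene bis-phenol
Product: 19 (2S)-2-[8-acetoxy-2,2-dimethyl-7-(3-methylbut-2-enyl)-2H-chromen-6-yl]chroman-7-yl acetate
Conditions: Ac2O, pyridine, DMAP (cat.), CH2Cl2, 0 °C → rt
Reagents that add atoms: acetic anhydride, CC(=O)OC(C)=O
Why: Routine DMAP-catalysed acetylation that masks both phenols against the oxidant of the next step and can be taken off later by base alone.

**Step 11**
Reactants: 19 the chromene diacetate
Product: 20 (2S)-2-[(3R,4R)-8-acetoxy-3,4-epoxy-2,2-dimethyl-7-(3-methylbut-2-enyl)chroman-6-yl]chroman-7-yl acetate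
Conditions: (R,R)-Mn(salen)Cl [salen = N,N'-bis(3,5-di-tert-butylsalicylidene)-1,2-cyclohexanediamine] (4 mol %), 4-phenylpyridine N-oxide (0.2 equiv), aq NaOCl (pH 11.3 buffer), CH2Cl2, 0 °C
Reagents that add atoms: sodium hypochlorite, [Na+].[O-]Cl
Why: Jacobsen–Katsuki epoxidation, for which 2,2-dimethylchromenes are the best substrate class and which is known to prefer the conjugated cis alkene over an isolated trisubstituted one, so the prenyl group should survive, and the (R,R)-catalyst delivers oxygen to the face that gives the (3R,4R)-epoxide under pure reagent control.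

**Step 12**
Reactants: 20 the (3R,4R)-epoxide
Product: 21 (2S)-2-[(3R,4R)-8-acetoxy-3,4-(carbonyldioxy)-2,2-dimethyl-7-(3-methylbut-2-enyl)chroman-6-yl]chroman-7-yl acetate (cis-fused cyclic carbonate)
Conditions: CO2 (10 bar), Al(III) amino-tris(phenolate) (2 mol %), Bu4NBr (5 mol %), 2-butanone, 70 °C
Reagents that add atoms: carbon dioxide, O=C=O
Why: Lewis acid/halide co-catalysed cycloaddition of CO2 to an epoxide, known for benzo-fused cyclic epoxides, in which bromide opens benzylic C4'' with inversion, the C3'' alkoxide takes up CO2 and the carbonate displaces bromide with a second inversion, so that C4'' is retained overall, C3''–O is never broken and the temporary five-membered ring can only be cis-fused.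

**Step 13**
Reactants: 21 the cis-carbonate diacetate
Product: 22 (3R,4R)-6-[(2S)-7-hydroxychroman-2-yl]-2,2-dimethyl-7-(3-methylbut-2-enyl)chromane-3,4,8-triol (target)
Conditions: K2CO3 (0.3 equiv), MeOH (degassed), 0 °C → rt; aq NH4Cl
Reagents that add atoms: none
Why: Base-catalysed transesterification that cleaves both aryl acetates and the cyclic carbonate at their acyl carbons only, so no bond at C3'', C4'' or C2 is touched, and it avoids the acid that could ionise the benzylic C4''–OH or cyclise the o-prenylphenol.

**Compound list**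

| No. | Name | SMILES | Role |
|---|---|---|---|
| 1 | 3,4-dihydroxyacetophenone | CC(=O)c1ccc(O)c(O)c1 | starting material |
| 2 | 3-chloro-3-methylbut-1-yne | C#CC(C)(C)Cl | starting material |
| 3 | 1-[3-hydroxy-4-(2-methylbut-3-yn-2-yloxy)phenyl]ethanone | CC(=O)c1ccc(OC(C)(C)C#C)c(O)c1 | intermediate |
| 4 | 2-methylbut-3-en-2-ol | C=CC(C)(C)O | starting material |
| 5 | lithium 2-methylbut-3-en-2-olate (not isolated) | [Li+].[O-]C(C)(C)C=C | intermediate |
| 6 | methyl 2-methylbut-3-en-2-yl carbonate | C=CC(C)(C)OC(=O)OC | intermediate |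
| 7 | 1-[3-(2-methylbut-3-en-2-yloxy)-4-(2-methylbut-3-yn-2-yloxy)phenyl]ethanone | CC(=O)c1ccc(OC(C)(C)C#C)c(OC(C)(C)C=C)c1 | intermediate |
| 8 | 2,4-dihydroxybenzaldehyde | O=Cc1ccc(O)cc1O | starting material |
| 9 | 2-hydroxy-4-(oxan-2-yloxy)benzaldehyde | O=Cc1ccc(OC2CCCCO2)cc1O | intermediate |
| 10 | (E)-enone (retro-chalcone) | O=C(/C=C/c1ccc(OC2CCCCO2)cc1O)c1ccc(OC(C)(C)C#C)c(OC(C)(C)C=C)c1 | intermediate |
| 11 | dihydrochalcone (not isolated) | O=C(CCc1ccc(OC2CCCCO2)cc1O)c1ccc(OC(C)(C)C#C)c(OC(C)(C)C=C)c1 | intermediate |
| 12 | (1R)-1,3-diarylpropan-1-ol | O[C@H](CCc1ccc(OC2CCCCO2)cc1O)c1ccc(OC(C)(C)C#C)c(OC(C)(C)C=C)c1 | intermediate |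
| 13 | (2S)-flavan, 7-O-THP | C#CC(C)(C)Oc1ccc([C@@H]2CCc3ccc(OC4CCCCO4)cc3O2)cc1OC(C)(C)C=C | intermediate |
| 14 | (2S)-flavan-7-ol bis-ether | C#CC(C)(C)Oc1ccc([C@@H]2CCc3ccc(O)cc3O2)cc1OC(C)(C)C=C | intermediate |
| 15 | (2S)-2-[3-hydroxy-2-(3-methylbut-2-enyl)-4-(2-methylbut-3-yn-2-yloxy)phenyl]chroman-7-ol (not isolated) | C#CC(C)(C)Oc1ccc([C@@H]2CCc3ccc(O)cc3O2)c(CC=C(C)C)c1O | intermediate |
| 16 | (2S)-2-[3,4-dihydroxy-5-(3-methylbuta-1,2-dienyl)-2-(3-methylbut-2-enyl)phenyl]chroman-7-ol (not isolated) | CC(C)=C=Cc1cc([C@@H]2CCc3ccc(O)cc3O2)c(CC=C(C)C)c(O)c1O | intermediate |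
| 17 | (Z)-o-quinone methide (not isolated) | CC(C)=C/C=C1/C=C([C@@H]2CCc3ccc(O)cc3O2)C(CC=C(C)C)=C(O)C1=O | intermediate |
| 18 | (2S)-2-[8-hydroxy-2,2-dimethyl-7-(3-methylbut-2-enyl)-2H-chromen-6-yl]chroman-7-ol | CC(C)=CCc1c([C@@H]2CCc3ccc(O)cc3O2)cc2c(c1O)OC(C)(C)C=C2 | intermediate |
| 19 | chromene diacetate | CC(C)=CCc1c([C@@H]2CCc3ccc(OC(C)=O)cc3O2)cc2c(c1OC(C)=O)OC(C)(C)C=C2 | intermediate |
| 20 | (3R,4R)-epoxide diacetate | CC(C)=CCc1c([C@@H]2CCc3ccc(OC(C)=O)cc3O2)cc2c(c1OC(C)=O)OC(C)(C)[C@@H]4O[C@H]24 | intermediate |
| 21 | (3R,4R)-cis-cyclic carbonate diacetate | CC(C)=CCc1c([C@@H]2CCc3ccc(OC(C)=O)cc3O2)cc2c(c1OC(C)=O)OC(C)(C)[C@@H]4OC(=O)O[C@H]24 | intermediate |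
| 22 | (3R,4R)-6-[(2S)-7-hydroxychroman-2-yl]-2,2-dimethyl-7-(3-methylbut-2-enyl)chromane-3,4,8-triol | CC(C)=CCc1c([C@@H]2CCc3ccc(O)cc3O2)cc2c(c1O)OC(C)(C)[C@H](O)[C@@H]2O | target |

**Step count**

Total steps: 13. Longest linear sequence: 11 (steps 1, 3, 5–13).

**Steps most likely to fail**

1. **Step 9.**
   - Process at risk: at the temperature that the propargyl shift needs, three processes may drain material. These are retro-ene loss of isoprene from the tertiary allyl ether, a shift to blocked C4' followed by a Cope shift to C6', and thermal cyclisation of the new o-prenylphenol.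
   - Fallback: the two events are separated and ring D is closed by π-acid catalysis instead of sigmatropy.
   - Setting out from 14, heating in toluene at 110 °C should trigger the allyl shift only, and 15 is isolated.
   - Acetylation (Ac2O, pyridine, DMAP) should give the propargyl ether diacetate F1. This keeps the 3'-OH from adding to the activated alkyne.
   - Ph3PAuNTf2 (2 mol %) in CH2Cl2 at rt should then effect the known 6-endo-dig hydroarylation of the aryl propargyl ether at C5', the only free ortho carbon.
   - The fallback comes back to the route at 19.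

2. **Step 12.**
   - Process at risk: slow halide opening of the epoxide next to the quaternary C2'', a Lewis-acid-induced 1,2-hydride shift to a chromanone, or leakage through a free C4'' cation with loss of stereochemical integrity.
   - Fallback: C4'' is erased and reset from C3''.
   - Setting out from 20, hydrolysis (THF/H2O, cat. HClO4, 0 °C) should give the 3,4-diol diacetate F2. It is epimeric at C4'' but fixed at C3''.
   - Activated MnO2 in CH2Cl2 should oxidise the benzylic hydroxyl only, giving the 3-hydroxychroman-4-one F3. The spatial arrangement at C3'' is unchanged; the descriptor becomes S by priority.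
   - Zn(BH4)2 in Et2O at −20 °C should reduce the chelated ketone from the face of C3''–H. This is also the face anti to the pseudo-axial C2'' methyl, so the product should be the cis-diol diacetate F4.
   - K2CO3/MeOH then removes the acetates, and the fallback comes back at 22.

3. **Step 6.**
   - Process at risk: 1,2-hydride transfer to the enone may outrun the 1,4-transfer because the β-aryl group is very electron-rich. This would lead to an easily ionised allylic alcohol. Alternatively, the second reduction may stall.
   - Fallback: the two reductions are done by boron reagents in separate operations.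
   - Setting out from 10, uncatalysed 1,4-hydroboration with catecholborane (3 equiv, one consumed by the phenol; THF, rt; aqueous work-up) should give 11, which is now isolated.
   - CBS reduction with the (S)-methyl oxazaborolidine and catecholborane in toluene at −78 °C, where alkene and alkyne are not hydroborated, should give the (R)-carbinol.
   - The fallback comes back at 12 and makes no compound outside the list (F0).

**Further compounds**

F1 | step 9 | (2S)-2-[3-acetoxy-2-(3-methylbut-2-enyl)-4-(2-methylbut-3-yn-2-yloxy)phenyl]chroman-7-yl acetate | C#CC(C)(C)Oc1ccc([C@@H]2CCc3ccc(OC(C)=O)cc3O2)c(CC=C(C)C)c1OC(C)=O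
F2 | step 12 | (2S)-2-[(3R)-8-acetoxy-3,4-dihydroxy-2,2-dimethyl-7-(3-methylbut-2-enyl)chroman-6-yl]chroman-7-yl acetate, C4 epimers | CC(C)=CCc1c([C@@H]2CCc3ccc(OC(C)=O)cc3O2)cc2c(c1OC(C)=O)OC(C)(C)[C@H](O)C2O
F3 | step 12 | (2S)-2-[(3S)-8-acetoxy-3-hydroxy-2,2-dimethyl-7-(3-methylbut-2-enyl)-4-oxochroman-6-yl]chroman-7-yl acetate | CC(C)=CCc1c([C@@H]2CCc3ccc(OC(C)=O)cc3O2)cc2c(c1OC(C)=O)OC(C)(C)[C@H](O)C2=O
F4 | step 12 | (2S)-2-[(3R,4R)-8-acetoxy-3,4-dihydroxy-2,2-dimethyl-7-(3-methylbut-2-enyl)chroman-6-yl]chroman-7-yl acetate | CC(C)=CCc1c([C@@H]2CCc3ccc(OC(C)=O)cc3O2)cc2c(c1OC(C)=O)OC(C)(C)[C@H](O)[C@@H]2O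
F0 | step 6 | none | none
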